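**Strategy.** The chromone is cut at C7–C8 of ring A. The C7 hydroxyl sits beside C8, and C8 is bonded to C8a, a carbon of pyranone ring C. C8 is therefore traced back to the CH-acidic methyl group at C2 of a monocyclic 4-pyranone, and C7 to an ester carbonyl that a Z-butenoate on the neighbouring ring carbon (future C4a) holds within reach. One alkoxide-mediated step joins C7 to C8, ejects methanol and aromatises ring A to the 7-hydroxy-5-methylchromone. The precursor is a 6-aryl-2-methyl-4-pyranone with a (Z)-methyl butenoate at C3, made by Stille coupling of an iodide whose position is fixed when the pyranone is assembled. A silyl-protected hydroxyethyl arm later becomes the hydroxypyranone.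

Key step: step 10

Remark: iodo enone 8 is expected as an E/Z mixture and aldol 10 as a racemate; both elements are erased in step 7, so neither is controlled. Locants C2 to C8a refer to the chromone of the target.

Step 1
Reactants: 1 3,5-dimethoxyphenylacetic acid
Product: 2 2-(3,5-dimethoxyphenyl)ethanol
Conditions: LiAlH4, THF, 0 °C to reflux; then H2O, aq NaOH
Reagents that add atoms: none
Why: Hydride reduction of a carboxylic acid with LiAlH4 proceeds through the aluminium carboxylate to the primary alcohol and leaves the aryl ethers untouched.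

Step 2
Reactants: 2 2-(3,5-dimethoxyphenyl)ethanol
Product: 3 [2-(3,5-dimethoxyphenyl)ethoxy]tri(propan-2-yl)silane
Conditions: i-Pr3SiCl, imidazole, DMF, rt
Reagents that add atoms: chlorotri(propan-2-yl)silane, CC(C)[Si](Cl)(C(C)C)C(C)C
Why: Imidazole-promoted silylation of a primary alcohol is reliable, and the bulky triisopropylsilyl ether is chosen because it should resist the chloroiminium reagent and the enolate and alkoxide bases ahead and, unlike an ester, cannot release a nucleophilic alkoxide next to the pyranone.

Step 3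
Reactants: 3 [2-(3,5-dimethoxyphenyl)ethoxy]tri(propan-2-yl)silane
Product: 5 2,4-dimethoxy-6-[2-(triisopropylsilyloxy)ethyl]benzaldehyde, via aryl iminium chloride 4 (not isolated)
Conditions: POCl3, DMF, 0 °C to 40 °C; then aq NaOAc
Reagents that add atoms: N,N-dimethylformamide, CN(C)C=O; water, O
Why: Vilsmeier–Haack formylation of a 5-alkylresorcinol dimethyl ether is expected at the ring position para to one methoxy group and ortho to the other (next to the alkyl arm) rather than at the crowded position between the two methoxy groups, and a primary triisopropylsilyl ether is expected to survive the chloroiminium salt at these temperatures.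

Step 4
Reactants: 6 acetylacetone (pentane-2,4-dione)
Product: 7 (E)-4-methoxypent-3-en-2-one
Conditions: HC(OMe)3, MeOH, p-toluenesulfonic acid (cat.), 55 °C
Reagents that add atoms: trimethyl orthoformate, COC(OC)OC
Why: Acid-catalysed ketalisation of one carbonyl of the symmetrical 1,3-diketone and loss of methanol (enol ether formation) gives a single vinylogous ester, the orthoformate taking up the water.

Step 5
Reactants: 7 (E)-4-methoxypent-3-en-2-one
Product: 8 3-iodo-4-methoxypent-3-en-2-one
Conditions: N-iodosuccinimide, CH2Cl2, 0 °C to rt, dark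
Reagents that add atoms: N-iodosuccinimide, O=C1CCC(=O)N1I
Why: Electrophilic iodination of a vinylogous ester occurs at its only nucleophilic carbon, C3, and doing it on this small fragment, before any electron-rich arene is present, fixes the halogen at the carbon that becomes C3 of the pyranone.

Step 6
Reactants: 5 2,4-dimethoxy-6-[2-(triisopropylsilyloxy)ethyl]benzaldehyde; 8 3-iodo-4-methoxypent-3-en-2-one
Product: 10 1-{2,4-dimethoxy-6-[2-(triisopropylsilyloxy)ethyl]phenyl}-1-hydroxy-4-iodo-5-methoxyhex-4-en-3-one (racemic), via lithium enolate 9 (not isolated)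
Conditions: 8, LiN(SiMe3)2, THF, −78 °C; then 5, −78 °C; AcOH, −78 °C
Reagents that add atoms: none
Why: Kinetic deprotonation of the β-methoxy enone at its acetyl methyl group and directed aldol addition of the cross-conjugated enolate to the non-enolisable aldehyde should give the racemic aldol, whose single stereocentre is of no consequence because it is oxidised away in step 7, while the cold acidic quench suppresses retro-aldol cleavage.

Step 7
Reactants: 10 1-{2,4-dimethoxy-6-[2-(triisopropylsilyloxy)ethyl]phenyl}-1-hydroxy-4-iodo-5-methoxyhex-4-en-3-one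
Product: 12 6-{2,4-dimethoxy-6-[2-(triisopropylsilyloxy)ethyl]phenyl}-3-iodo-2-methyl-4H-pyran-4-one, via diketone 11 (not isolated)
Conditions: Dess–Martin periodinane, pyridine, CH2Cl2, 0 °C to rt; then TFA, 0 °C to rt
Reagents that add atoms: none
Why: Dess–Martin oxidation under pyridine buffer converts the acid-sensitive benzylic β-hydroxy ketone into the enolised 1,3-diketone, and trifluoroacetic acid then lets the enol oxygen of the aryl ketone add to the methoxy-bearing carbon and expel methanol (6-endo addition–elimination, the classical acid closure of β-alkoxy enone diketones to 4-pyranones), which necessarily places iodine between the methyl-bearing carbon and the carbonyl.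

Step 8
Reactants: 13 methyl but-2-ynoate
Product: 14 methyl (Z)-3-(trimethylstannyl)but-2-enoate
Conditions: Me6Sn2, MeLi, THF, −20 °C; CuSPh, −20 °C; then 13, −78 °C then −48 °C, 4 h; MeOH
Reagents that add atoms: lithium (phenylthio)(trimethylstannyl)cuprate (made in the flask from Me6Sn2, MeLi and CuSPh), [Li+].C[Sn](C)(C)[Cu-]Sc1ccccc1
Why: Stannylcupration of the ynoate puts tin on C3, and letting the adduct equilibrate at −48 °C before protonation should give the thermodynamically preferred Z isomer with tin cis to the ester, the geometry that the coupling must transfer.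

Step 9
Reactants: 12 6-{2,4-dimethoxy-6-[2-(triisopropylsilyloxy)ethyl]phenyl}-3-iodo-2-methyl-4H-pyran-4-one; 14 methyl (Z)-3-(trimethylstannyl)but-2-enoate
Product: 15 methyl (Z)-3-(6-{2,4-dimethoxy-6-[2-(triisopropylsilyloxy)ethyl]phenyl}-2-methyl-4-oxo-4H-pyran-3-yl)but-2-enoate
Conditions: Pd(PPh3)4 (cat.), CuI (cat.), CsF, DMF, 45 °C
Reagents that add atoms: none
Why: Stille coupling of the activated α-iodo enone with the vinylstannane proceeds with retention of alkene geometry, so the pyranone ends up cis to the ester, and CuI with fluoride is used because it accelerates transmetalation of hindered, electron-poor stannanes.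

Step 10
Reactants: 15 methyl (Z)-3-(6-{2,4-dimethoxy-6-[2-(triisopropylsilyloxy)ethyl]phenyl}-2-methyl-4-oxo-4H-pyran-3-yl)but-2-enoate
Product: 16 2-{2,4-dimethoxy-6-[2-(triisopropylsilyloxy)ethyl]phenyl}-7-hydroxy-5-methyl-4H-chromen-4-one
Conditions: NaOMe, MeOH, rt to 60 °C; then aq HCl
Reagents that add atoms: none
Why: Methoxide reversibly deprotonates the C2 methyl group of the 4-pyranone (future C8), a vinylogous methyl ketone, and the dienolate carbon adds to the ester carbonyl (future C7) held on the same side of the butenoate double bond; loss of methoxide from the tetrahedral intermediate gives an 8H-chromene-4,7-dione that enolises to the phenol, and formation of the phenoxide pulls the equilibria to the product. The closest known chemistry is the Dieckmann-type Claisen cyclisation of δ-keto esters to resorcinols, combined with the established alkoxide-mediated lateral condensations of 2-methyl-4-pyranones. Ring A closes in the 6-exo-trig mode, the ester C=O being exocyclic to the six-membered ring that forms. No stereocentre is created; the Z alkene from step 9 is absorbed into the aromatic ring, and any E isomer can re-enter through reversible deprotonation of the butenoate methyl group (future C5 methyl) under the same conditions. The step requires that C8 bond to C7 and to nothing else, which the substrate secures because the pyranone methyl carbanion is the only nucleophile that can reach the ester through a six-membered transition state (its addition to the alkene carbons would make four- or five-membered rings), while the silyl and aryl ethers are inert to methoxide and the matched NaOMe/methyl ester pair makes transesterification and reversible methoxide addition to the pyranone harmless.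

Step 11
Reactants: 16 2-{2,4-dimethoxy-6-[2-(triisopropylsilyloxy)ethyl]phenyl}-7-hydroxy-5-methyl-4H-chromen-4-one
Product: 17 2-{2,4-dimethoxy-6-[2-(triisopropylsilyloxy)ethyl]phenyl}-7-methoxy-5-methyl-4H-chromen-4-one
Conditions: MeI, K2CO3, acetone, reflux
Reagents that add atoms: iodomethane, CI
Why: Williamson methylation of the acidic 7-hydroxyl (a vinylogous acid) masks it for the strongly basic acylation in step 14 with a group that leaves in the final ether cleavage.

Step 12
Reactants: 17 2-{2,4-dimethoxy-6-[2-(triisopropylsilyloxy)ethyl]phenyl}-7-methoxy-5-methyl-4H-chromen-4-one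
Product: 18 2-[2-(2-hydroxyethyl)-4,6-dimethoxyphenyl]-7-methoxy-5-methyl-4H-chromen-4-one
Conditions: HF·pyridine, pyridine, THF, 0 °C to rt
Reagents that add atoms: none
Why: Fluoride-driven cleavage of the Si–O bond under buffered, slightly acidic conditions frees the primary alcohol without generating an alkoxide that could add to C2 of the chromone.

Step 13
Reactants: 18 2-[2-(2-hydroxyethyl)-4,6-dimethoxyphenyl]-7-methoxy-5-methyl-4H-chromen-4-one
Product: 19 [3,5-dimethoxy-2-(7-methoxy-5-methyl-4-oxo-4H-chromen-2-yl)phenyl]acetic acid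
Conditions: 2,2,6,6-tetramethylpiperidin-1-oxyl (cat.), PhI(OAc)2, MeCN/H2O, rt
Reagents that add atoms: water, O
Why: Oxoammonium-catalysed oxidation with PhI(OAc)2 as terminal oxidant (TEMPO oxidation) takes a primary alcohol through the aldehyde hydrate to the carboxylic acid in aqueous acetonitrile and is mild enough for the aryl ethers and the chromone.

Step 14
Reactants: 19 [3,5-dimethoxy-2-(7-methoxy-5-methyl-4-oxo-4H-chromen-2-yl)phenyl]acetic acid; 20 2,2,6-trimethyl-4H-1,3-dioxin-4-one
Product: 23 6-(3-{3,5-dimethoxy-2-[7-methoxy-5-methyl-4-oxo-4H-chromen-2-yl]phenyl}-2-oxopropyl)-2,2-dimethyl-4H-1,3-dioxin-4-one, via acyl imidazolide 21 (not isolated), via lithium dienolate 22 (not isolated)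
Conditions: 19, 1,1'-carbonyldiimidazole, THF, rt; 20 (excess), LiN(SiMe3)2, THF, −78 °C; add 21, −78 °C to −40 °C; AcOH, −78 °C
Reagents that add atoms: none
Why: Vinylogous Claisen acylation of the dioxinone dienolate at its γ-carbon by an acyl imidazole is a standard route to keto-dioxinones; excess dienolate absorbs the acidic product proton, the imidazolide is too mild to acylate C3 of the chromone, and the cold quench gives the stabilised product enolate no time to add to C2 of the chromone.

Step 15
Reactants: 23 6-(3-{3,5-dimethoxy-2-[7-methoxy-5-methyl-4-oxo-4H-chromen-2-yl]phenyl}-2-oxopropyl)-2,2-dimethyl-4H-1,3-dioxin-4-one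
Product: 25 2-{2-[(4-hydroxy-2-oxo-2H-pyran-6-yl)methyl]-4,6-dimethoxyphenyl}-7-methoxy-5-methyl-4H-chromen-4-one, via acylketene 24 (not isolated)
Conditions: toluene, 110 °C
Reagents that add atoms: none
Why: On heating, the dioxinone undergoes a retro-hetero-Diels–Alder loss of acetone to an acylketene that is captured by the enol oxygen of the neighbouring ketone, a neutral six-membered lactonisation that gives the 4-hydroxy-2-pyranone directly.

Step 16
Reactants: 25 2-{2-[(4-hydroxy-2-oxo-2H-pyran-6-yl)methyl]-4,6-dimethoxyphenyl}-7-methoxy-5-methyl-4H-chromen-4-one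
Product: 26 2-{2,4-dihydroxy-6-[(4-hydroxy-2-oxo-2H-pyran-6-yl)methyl]phenyl}-7-hydroxy-5-methyl-4H-chromen-4-one (target)
Conditions: BBr3 (excess), CH2Cl2, −78 °C to rt; then MeOH, H2O
Reagents that add atoms: none
Why: BBr3 cleaves the three aryl methyl ethers by Lewis acid-assisted bromide attack on the methyl groups, conditions that chromones and 4-hydroxy-2-pyranones are expected to tolerate, and hydrolytic work-up releases the free hydroxyl groups of the target.

**Compound list**

1 | 3,5-dimethoxyphenylacetic acid | COc1cc(CC(=O)O)cc(OC)c1 | starting material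
2 | 2-(3,5-dimethoxyphenyl)ethanol | COc1cc(CCO)cc(OC)c1 | intermediate
3 | [2-(3,5-dimethoxyphenyl)ethoxy]tri(propan-2-yl)silane | COc1cc(CCO[Si](C(C)C)(C(C)C)C(C)C)cc(OC)c1 | intermediate
4 | N-({2,4-dimethoxy-6-[2-(triisopropylsilyloxy)ethyl]phenyl}methylidene)-N-methylmethanaminium chloride (formed in the flask, not isolated) | C[N+](C)=Cc1c(OC)cc(OC)cc1CCO[Si](C(C)C)(C(C)C)C(C)C.[Cl-] | intermediate
5 | 2,4-dimethoxy-6-[2-(triisopropylsilyloxy)ethyl]benzaldehyde | O=Cc1c(OC)cc(OC)cc1CCO[Si](C(C)C)(C(C)C)C(C)C | intermediate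
6 | acetylacetone (pentane-2,4-dione) | CC(=O)CC(C)=O | starting material
7 | (E)-4-methoxypent-3-en-2-one | CO/C(C)=C/C(C)=O | intermediate
8 | 3-iodo-4-methoxypent-3-en-2-one (E/Z mixture, geometry not controlled) | COC(C)=C(I)C(C)=O | intermediate
9 | lithium 3-iodo-4-methoxypenta-1,3-dien-2-olate (formed in the flask, not isolated) | [Li+].[O-]C(=C)C(I)=C(C)OC | intermediate
10 | 1-{2,4-dimethoxy-6-[2-(triisopropylsilyloxy)ethyl]phenyl}-1-hydroxy-4-iodo-5-methoxyhex-4-en-3-one (racemic) | COC(C)=C(I)C(=O)CC(O)c1c(OC)cc(OC)cc1CCO[Si](C(C)C)(C(C)C)C(C)C | intermediate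
11 | 1-{2,4-dimethoxy-6-[2-(triisopropylsilyloxy)ethyl]phenyl}-4-iodo-5-methoxyhex-4-ene-1,3-dione (formed in the flask, not isolated) | COC(C)=C(I)C(=O)CC(=O)c1c(OC)cc(OC)cc1CCO[Si](C(C)C)(C(C)C)C(C)C | intermediate
12 | 6-{2,4-dimethoxy-6-[2-(triisopropylsilyloxy)ethyl]phenyl}-3-iodo-2-methyl-4H-pyran-4-one | Cc1oc(-c2c(OC)cc(OC)cc2CCO[Si](C(C)C)(C(C)C)C(C)C)cc(=O)c1I | intermediate
13 | methyl but-2-ynoate | CC#CC(=O)OC | starting material
14 | methyl (Z)-3-(trimethylstannyl)but-2-enoate (tin cis to the ester) | C[Sn](C)(C)/C(C)=C\C(=O)OC | intermediate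
15 | methyl (Z)-3-(6-{2,4-dimethoxy-6-[2-(triisopropylsilyloxy)ethyl]phenyl}-2-methyl-4-oxo-4H-pyran-3-yl)but-2-enoate (pyranone cis to the ester) | Cc1oc(-c2c(OC)cc(OC)cc2CCO[Si](C(C)C)(C(C)C)C(C)C)cc(=O)c1/C(C)=C\C(=O)OC | intermediate
16 | 2-{2,4-dimethoxy-6-[2-(triisopropylsilyloxy)ethyl]phenyl}-7-hydroxy-5-methyl-4H-chromen-4-one | Cc1cc(O)cc2oc(-c3c(OC)cc(OC)cc3CCO[Si](C(C)C)(C(C)C)C(C)C)cc(=O)c12 | intermediate
17 | 2-{2,4-dimethoxy-6-[2-(triisopropylsilyloxy)ethyl]phenyl}-7-methoxy-5-methyl-4H-chromen-4-one | Cc1cc(OC)cc2oc(-c3c(OC)cc(OC)cc3CCO[Si](C(C)C)(C(C)C)C(C)C)cc(=O)c12 | intermediate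
18 | 2-[2-(2-hydroxyethyl)-4,6-dimethoxyphenyl]-7-methoxy-5-methyl-4H-chromen-4-one | Cc1cc(OC)cc2oc(-c3c(OC)cc(OC)cc3CCO)cc(=O)c12 | intermediate
19 | [3,5-dimethoxy-2-(7-methoxy-5-methyl-4-oxo-4H-chromen-2-yl)phenyl]acetic acid | Cc1cc(OC)cc2oc(-c3c(OC)cc(OC)cc3CC(=O)O)cc(=O)c12 | intermediate
20 | 2,2,6-trimethyl-4H-1,3-dioxin-4-one | CC1=CC(=O)OC(C)(C)O1 | starting material
21 | 2-{2-[2-(1H-imidazol-1-yl)-2-oxoethyl]-4,6-dimethoxyphenyl}-7-methoxy-5-methyl-4H-chromen-4-one (formed in the flask, not isolated) | Cc1cc(OC)cc2oc(-c3c(OC)cc(OC)cc3CC(=O)n4ccnc4)cc(=O)c12 | intermediate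
22 | lithium 2,2-dimethyl-6-methylidene-6H-1,3-dioxin-4-olate (formed in the flask, not isolated) | [Li+].[O-]C1=CC(=C)OC(C)(C)O1 | intermediate
23 | 6-(3-{3,5-dimethoxy-2-[7-methoxy-5-methyl-4-oxo-4H-chromen-2-yl]phenyl}-2-oxopropyl)-2,2-dimethyl-4H-1,3-dioxin-4-one | Cc1cc(OC)cc2oc(-c3c(OC)cc(OC)cc3CC(=O)CC4=CC(=O)OC(C)(C)O4)cc(=O)c12 | intermediate
24 | 6-[3,5-dimethoxy-2-(7-methoxy-5-methyl-4-oxo-4H-chromen-2-yl)phenyl]-3,5-dioxohex-1-en-1-one (acylketene, formed in the flask, not isolated) | Cc1cc(OC)cc2oc(-c3c(OC)cc(OC)cc3CC(=O)CC(=O)C=C=O)cc(=O)c12 | intermediate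
25 | 2-{2-[(4-hydroxy-2-oxo-2H-pyran-6-yl)methyl]-4,6-dimethoxyphenyl}-7-methoxy-5-methyl-4H-chromen-4-one | Cc1cc(OC)cc2oc(-c3c(OC)cc(OC)cc3Cc4cc(O)cc(=O)o4)cc(=O)c12 | intermediate
26 | 2-{2,4-dihydroxy-6-[(4-hydroxy-2-oxo-2H-pyran-6-yl)methyl]phenyl}-7-hydroxy-5-methyl-4H-chromen-4-one (no stereocentres) | Cc1cc(O)cc2oc(-c3c(O)cc(O)cc3Cc3cc(O)cc(=O)o3)cc(=O)c12 | target

**Step count and risk**

Total step count: 16. Longest linear sequence: 13 steps (steps 1, 2, 3, 6, 7, 9, 10, 11, 12, 13, 14, 15, 16).

Step 10 (key step). What may go wrong: methoxide adds to C2 or C6 of the pyranone and the ring-opened enol ethers are diverted (for example by retro-Claisen cleavage) faster than the methyl carbanion closes onto the ester, or closure stalls because an E-configured ester does not equilibrate. The fallback takes ring A ready-made from an orcinol unit and closes ring C instead. Setting out from aldehyde 5, a Claisen–Schmidt condensation with the known acetophenone 1-(2-hydroxy-4-methoxy-6-methylphenyl)ethanone F1 (KOH, EtOH, rt) would give the chalcone (E)-3-{2,4-dimethoxy-6-[2-(triisopropylsilyloxy)ethyl]phenyl}-1-(2-hydroxy-4-methoxy-6-methylphenyl)prop-2-en-1-one F2. Iodine-catalysed oxidative cyclisation in DMSO (I2 cat., 110 °C) would then give the 2-arylchromone 17, where the main route is rejoined.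

Step 9. What may go wrong: transmetalation between the hindered, electron-poor stannane and the hindered pyranonyl–palladium species is slow, so protodestannylation, homocoupling or Z/E scrambling overtake the cross-coupling. The fallback replaces the tin reagent by a Heck reaction. Setting out from iodide 12, coupling with methyl crotonate (Pd(OAc)2, Bu4NCl, NaHCO3, DMF, 80 °C) should give the E ester methyl (E)-3-(6-{2,4-dimethoxy-6-[2-(triisopropylsilyloxy)ethyl]phenyl}-2-methyl-4-oxo-4H-pyran-3-yl)but-2-enoate F3. On exposure to NaOMe in MeOH as in step 10, reversible deprotonation at the butenoate methyl group and reversible conjugate addition of methoxide interconvert the alkene isomers. Only the Z form can cyclise, so the material should funnel to chromone 16, where the route is rejoined.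

Step 14. What may go wrong: the dienolate acts as a base towards the benzylic CH2 of the acyl imidazole instead of as a nucleophile, or the stabilised enolate of the product adds to C2 of the chromone before the quench. The fallback forms the C–C bond at the aldehyde oxidation level under Lewis acid instead of strong base. Setting out from alcohol 18, Dess–Martin oxidation would give [3,5-dimethoxy-2-(7-methoxy-5-methyl-4-oxo-4H-chromen-2-yl)phenyl]acetaldehyde F4. The silyl dienol ether 2,2-dimethyl-6-methylidene-4-(trimethylsilyloxy)-6H-1,3-dioxine F5 (from 20 with LiN(SiMe3)2 and Me3SiCl) would add to it under BF3·OEt2 at −78 °C (vinylogous Mukaiyama aldol). This should give racemic 6-(3-{3,5-dimethoxy-2-[7-methoxy-5-methyl-4-oxo-4H-chromen-2-yl]phenyl}-2-hydroxypropyl)-2,2-dimethyl-4H-1,3-dioxin-4-one F6, and a second Dess–Martin oxidation would deliver keto-dioxinone 23, where the route is rejoined.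

**Further compounds**

F1 | step 10 | 1-(2-hydroxy-4-methoxy-6-methylphenyl)ethanone | CC(=O)c1c(C)cc(OC)cc1O
F2 | step 10 | (E)-3-{2,4-dimethoxy-6-[2-(triisopropylsilyloxy)ethyl]phenyl}-1-(2-hydroxy-4-methoxy-6-methylphenyl)prop-2-en-1-one | COc1cc(C)c(C(=O)/C=C/c2c(OC)cc(OC)cc2CCO[Si](C(C)C)(C(C)C)C(C)C)c(O)c1
F3 | step 9 | methyl (E)-3-(6-{2,4-dimethoxy-6-[2-(triisopropylsilyloxy)ethyl]phenyl}-2-methyl-4-oxo-4H-pyran-3-yl)but-2-enoate | Cc1oc(-c2c(OC)cc(OC)cc2CCO[Si](C(C)C)(C(C)C)C(C)C)cc(=O)c1/C(C)=C/C(=O)OC
F4 | step 14 | [3,5-dimethoxy-2-(7-methoxy-5-methyl-4-oxo-4H-chromen-2-yl)phenyl]acetaldehyde | Cc1cc(OC)cc2oc(-c3c(OC)cc(OC)cc3CC=O)cc(=O)c12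
F5 | step 14 | 2,2-dimethyl-6-methylidene-4-(trimethylsilyloxy)-6H-1,3-dioxine | C=C1C=C(O[Si](C)(C)C)OC(C)(C)O1
F6 | step 14 | 6-(3-{3,5-dimethoxy-2-[7-methoxy-5-methyl-4-oxo-4H-chromen-2-yl]phenyl}-2-hydroxypropyl)-2,2-dimethyl-4H-1,3-dioxin-4-one (racemic) | Cc1cc(OC)cc2oc(-c3c(OC)cc(OC)cc3CC(O)CC4=CC(=O)OC(C)(C)O4)cc(=O)c12
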